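The route rests on the five-membered ring: the carbinol carbon C4 (then a ketone), flanked by ring-fusion C5–H and the methyl-bearing quaternary ring-fusion carbon C1, is the retron of a 3,3-disubstituted 4-pentenal. In one operation an acyclic (E,E)-allyl vinyl ether undergoes Claisen rearrangement (C1–C5 bond) and the aldehyde so formed adds across its new vinyl group under Rh catalysis (C3–C4 bond), giving the cyclopentanone with both stereocentres set from the bought C6 stereocentre of an (S)-lactone. Isopropyl addition, aldol closure of the seven-membered ring through its C8=C9 enal, and acylation of C6–OH complete the synthesis.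

Key step: step 7

Remark: daucane numbering is used throughout (C1 ring-fusion C–CH3; C2, C3 ring CH2; C4 C(OH)iPr; C5 ring-fusion CH; C6 CH–O-acyl; C7 CH2; C8 C–CHO with C14 the CHO carbon; C9 =CH; C10 CH2). TBS = tert-butyldimethylsilyl. Compounds 1, 3 and 16 are assumed to be purchased.

Step 1
Reactants: 1 4-(TBS-oxy)but-1-yne
Product: 2 (E)-5-(TBS-oxy)-3-methylpent-2-en-1-ol
Conditions: AlMe3 (2.5 equiv), Cp2ZrCl2 (0.25 equiv), CH2Cl2, 0 °C → rt; then (CH2O)n, THF, rt; aq. Rochelle salt
Reagents that add atoms: trimethylaluminium, C[Al](C)C; paraformaldehyde (formaldehyde unit), C=O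
Why: Zr-catalysed syn-carboalumination (Negishi) places Me and Al cis on the terminal alkyne and the alkenylalane is trapped by formaldehyde with retention, so only the (E)-trisubstituted allylic alcohol should form (no stereocentre).

Step 2
Reactants: 3 (S)-5-(hydroxymethyl)dihydrofuran-2(3H)-one
Product: 4 (S)-5-oxotetrahydrofuran-2-carbaldehyde
Conditions: Dess–Martin periodinane, CH2Cl2, 0 °C → rt; filtered and used crude
Reagents that add atoms: none
Why: Dess–Martin oxidation of the primary alcohol under neutral conditions should give the α-oxy aldehyde without epimerising C6, the bought stereocentre.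

Step 3
Reactants: 4 (S)-5-oxotetrahydrofuran-2-carbaldehyde
Product: 5 (S)-5-[(E)-2-iodovinyl]dihydrofuran-2(3H)-one
Conditions: CrCl2 (6 equiv), CHI3 (2 equiv), THF–dioxane, 0 °C → rt
Reagents that add atoms: iodoform, IC(I)I
Why: Takai iodo-olefination via a gem-dichromium species should give the (E)-vinyl iodide preferentially under non-basic conditions that leave the lactone and C6 untouched.

Step 4
Reactants: 5 (S)-5-[(E)-2-iodovinyl]dihydrofuran-2(3H)-one
Product: 6 (4S,5E)-6-iodohex-5-ene-1,4-diol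
Conditions: LiBH4, THF, 0 °C → rt
Reagents that add atoms: none
Why: Lithium borohydride reduces the lactone to the 1,4-diol chemoselectively, the vinyl iodide and the C6 configuration being unaffected.

Step 5
Reactants: 6 (4S,5E)-6-iodohex-5-ene-1,4-diol
Product: 7 (4S,5E)-1,4-bis(TBS-oxy)-6-iodohex-5-ene
Conditions: TBSCl, imidazole, DMF, rt
Reagents that add atoms: tert-butyldimethylsilyl chloride, CC(C)(C)[Si](C)(C)Cl
Why: Standard silylation of both hydroxyls gives the bis-silyl ether, whose primary/secondary difference allows selective unmasking later.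

Step 6
Reactants: 2 (E)-5-(TBS-oxy)-3-methylpent-2-en-1-ol; 7 (4S,5E)-1,4-bis(TBS-oxy)-6-iodohex-5-ene
Product: 8 (4S,5E)-1,4-bis(TBS-oxy)-6-{[(2E)-5-(TBS-oxy)-3-methylpent-2-en-1-yl]oxy}hex-5-ene
Conditions: CuI (10 mol %), 3,4,7,8-tetramethyl-1,10-phenanthroline (20 mol %), Cs2CO3, toluene, 80 °C
Reagents that add atoms: none
Why: Cu-catalysed Ullmann-type C–O coupling of an alkenyl iodide with an allylic alcohol proceeds with retention of the (E)-alkene geometry and, at 80 °C, should stay below the onset of the Claisen rearrangement.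

Step 7
Reactants: 8 (4S,5E)-1,4-bis(TBS-oxy)-6-{[(2E)-5-(TBS-oxy)-3-methylpent-2-en-1-yl]oxy}hex-5-ene
Product: 10 (2S,3R)-2-[(1S)-1,4-bis(TBS-oxy)butyl]-3-[2-(TBS-oxy)ethyl]-3-methylcyclopentan-1-one, via pentenal 9 (not isolated)
Conditions: [Rh(cod)Cl]2 (5 mol %), dppe (10 mol %), PhCN, 150 °C, sealed tube, Ar
Reagents that add atoms: none
Why: Heating triggers a thermal Claisen rearrangement of 8 through a chair transition state (C3–O broken, C1–C5 formed) to the 3,3-disubstituted 4-pentenal 9, which the Rh(I)–diphosphine consumes by aldehyde C–H oxidative addition, hydride transfer to C2 and acyl–C3 reductive elimination (intramolecular hydroacylation). The closest known reaction type is the one-pot Claisen rearrangement/Rh-catalysed hydroacylation of allyl vinyl ethers to cyclopentanones. Only the five-membered ring is closed, by C4–C3 reductive elimination from a six-membered acyl-rhodacycle (formally 5-endo-trig on the vinyl group); the [3,3] step closes no ring. C1 and C5 arise together: in the chair the (E)-allyl unit puts CH2CH2OTBS equatorial and Me axial and the (E)-enol ether puts the C6 chain equatorial, which fixes Me cis to the C6 chain, while the C6 stereocentre selects the enol-ether face (C7 chain anti to the forming bond, C6–O inside, C6–H outside), which should give (2S,3R). The step needs this facial selectivity, which the allylic silyloxy centre secures only moderately (the minor C1,C5-diastereomer should be separable at 10), and chemoselective acyl addition to the vinyl group, secured because it is the only C=C in 9, sits on a quaternary carbon and so cannot isomerise, and belongs to the fastest substrate class for hydroacylation. C5 should not epimerise under the neutral conditions and C6 is untouched.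

Step 8
Reactants: 10 (2S,3R)-2-[(1S)-1,4-bis(TBS-oxy)butyl]-3-[2-(TBS-oxy)ethyl]-3-methylcyclopentan-1-one
Product: 11 (1R,2S,3R)-2-[(1S)-1,4-bis(TBS-oxy)butyl]-3-[2-(TBS-oxy)ethyl]-3-methyl-1-(propan-2-yl)cyclopentan-1-ol
Conditions: i-PrMgCl, anhydrous CeCl3, THF, −78 → 0 °C
Reagents that add atoms: isopropylmagnesium chloride, CC(C)[Mg]Cl
Why: Organocerium 1,2-addition suppresses enolisation and β-hydride reduction, and the nucleophile should approach the ketone face anti to the adjacent C5 side chain, so that C4 is set with OH cis to that chain and to C1–Me (R).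

Step 9
Reactants: 11 (1R,2S,3R)-2-[(1S)-1,4-bis(TBS-oxy)butyl]-3-[2-(TBS-oxy)ethyl]-3-methyl-1-(propan-2-yl)cyclopentan-1-ol
Product: 12 (1R,2S,3R)-2-[(1S)-1-(TBS-oxy)-4-hydroxybutyl]-3-(2-hydroxyethyl)-3-methyl-1-(propan-2-yl)cyclopentan-1-ol
Conditions: HF·pyridine, pyridine, THF, 0 °C
Reagents that add atoms: none
Why: Buffered HF·pyridine cleaves the two unhindered primary TBS ethers much faster than the secondary C6 ether next to the ring, a routine primary/secondary desilylation selectivity.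

Step 10
Reactants: 12 (1R,2S,3R)-2-[(1S)-1-(TBS-oxy)-4-hydroxybutyl]-3-(2-hydroxyethyl)-3-methyl-1-(propan-2-yl)cyclopentan-1-ol
Product: 13 (4S)-4-(TBS-oxy)-4-[(1S,2R,5R)-2-hydroxy-5-methyl-5-(2-oxoethyl)-2-(propan-2-yl)cyclopentyl]butanal
Conditions: Dess–Martin periodinane, CH2Cl2, rt
Reagents that add atoms: none
Why: Dess–Martin oxidation converts both primary alcohols into aldehydes, while the tertiary C4 hydroxyl cannot be oxidised and, being trans to the C1 side chain, cannot form a lactol with C9.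

Step 11
Reactants: 13 (4S)-4-(TBS-oxy)-4-[(1S,2R,5R)-2-hydroxy-5-methyl-5-(2-oxoethyl)-2-(propan-2-yl)cyclopentyl]butanal
Product: 14 (3R,3aS,4S,8aR)-4-(TBS-oxy)-3-hydroxy-8a-methyl-3-(propan-2-yl)-1,2,3,3a,4,5,8,8a-octahydroazulene-6-carbaldehyde
Conditions: piperidine (cat.), AcOH (cat.), benzene, 60 °C, 0.01 M
Reagents that add atoms: none
Why: Amine-catalysed intramolecular aldol condensation should close the seven-membered ring through the unhindered C14/C8 enamine attacking the C9 aldehyde (the alternative C10 nucleophile is neopentyl), and dehydration then gives the C8=C9 enal without touching any stereocentre.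

Step 12
Reactants: 14 (3R,3aS,4S,8aR)-4-(TBS-oxy)-3-hydroxy-8a-methyl-3-(propan-2-yl)-1,2,3,3a,4,5,8,8a-octahydroazulene-6-carbaldehyde
Product: 15 (3R,3aS,4S,8aR)-3,4-dihydroxy-8a-methyl-3-(propan-2-yl)-1,2,3,3a,4,5,8,8a-octahydroazulene-6-carbaldehyde
Conditions: HF·pyridine, THF, rt
Reagents that add atoms: none
Why: Unbuffered HF·pyridine at room temperature removes the remaining secondary silyl ether, the enal and the tertiary alcohol being stable to these non-basic conditions.

Step 13
Reactants: 15 (3R,3aS,4S,8aR)-3,4-dihydroxy-8a-methyl-3-(propan-2-yl)-1,2,3,3a,4,5,8,8a-octahydroazulene-6-carbaldehyde; 16 4-acetoxybenzoyl chloride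
Product: 18 [(3R,3aS,4S,8aR)-6-formyl-3-hydroxy-8a-methyl-3-(propan-2-yl)-1,2,3,3a,4,5,8,8a-octahydroazulen-4-yl] 4-hydroxybenzoate, via aryl acetate 17 (not isolated)
Conditions: pyridine, DMAP (cat.), CH2Cl2, 0 °C → rt; then MeOH, K2CO3 (cat.), 0 °C
Reagents that add atoms: none
Why: DMAP-catalysed acylation should occur only at the secondary C6 hydroxyl (the tertiary C4–OH is inert) with retention, and brief methanolysis then cleaves the far more labile aryl acetate selectively, the resulting phenoxide deactivating the benzoate toward exchange.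

Compound list
1 | 4-(TBS-oxy)but-1-yne | C#CCCO[Si](C)(C)C(C)(C)C | starting material
2 | (E)-5-(TBS-oxy)-3-methylpent-2-en-1-ol | C/C(CCO[Si](C)(C)C(C)(C)C)=C\CO | intermediate
3 | (S)-5-(hydroxymethyl)dihydrofuran-2(3H)-one | OC[C@@H]1CCC(=O)O1 | starting material
4 | (S)-5-oxotetrahydrofuran-2-carbaldehyde | O=C[C@@H]1CCC(=O)O1 | intermediate
5 | (S)-5-[(E)-2-iodovinyl]dihydrofuran-2(3H)-one | I/C=C/[C@@H]1CCC(=O)O1 | intermediate
6 | (4S,5E)-6-iodohex-5-ene-1,4-diol | I/C=C/[C@@H](O)CCCO | intermediate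
7 | (4S,5E)-1,4-bis(TBS-oxy)-6-iodohex-5-ene | I/C=C/[C@@H](O[Si](C)(C)C(C)(C)C)CCCO[Si](C)(C)C(C)(C)C | intermediate
8 | (4S,5E)-1,4-bis(TBS-oxy)-6-{[(2E)-5-(TBS-oxy)-3-methylpent-2-en-1-yl]oxy}hex-5-ene | CC(C)(C)[Si](C)(C)OCC/C(C)=C/CO/C=C/[C@@H](O[Si](C)(C)C(C)(C)C)CCCO[Si](C)(C)C(C)(C)C | intermediate
9 | (2S,3S)-2-[(1S)-1,4-bis(TBS-oxy)butyl]-3-[2-(TBS-oxy)ethyl]-3-methylpent-4-enal | O=C[C@@H]([C@@](C)(CCO[Si](C)(C)C(C)(C)C)C=C)[C@@H](O[Si](C)(C)C(C)(C)C)CCCO[Si](C)(C)C(C)(C)C | intermediate (not isolated)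
10 | (2S,3R)-2-[(1S)-1,4-bis(TBS-oxy)butyl]-3-[2-(TBS-oxy)ethyl]-3-methylcyclopentan-1-one | O=C1CC[C@](C)(CCO[Si](C)(C)C(C)(C)C)[C@H]1[C@@H](O[Si](C)(C)C(C)(C)C)CCCO[Si](C)(C)C(C)(C)C | intermediate
11 | (1R,2S,3R)-2-[(1S)-1,4-bis(TBS-oxy)butyl]-3-[2-(TBS-oxy)ethyl]-3-methyl-1-(propan-2-yl)cyclopentan-1-ol | CC(C)[C@]1(O)CC[C@](C)(CCO[Si](C)(C)C(C)(C)C)[C@H]1[C@@H](O[Si](C)(C)C(C)(C)C)CCCO[Si](C)(C)C(C)(C)C | intermediate
12 | (1R,2S,3R)-2-[(1S)-1-(TBS-oxy)-4-hydroxybutyl]-3-(2-hydroxyethyl)-3-methyl-1-(propan-2-yl)cyclopentan-1-ol | CC(C)[C@]1(O)CC[C@](C)(CCO)[C@H]1[C@@H](O[Si](C)(C)C(C)(C)C)CCCO | intermediate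
13 | (4S)-4-(TBS-oxy)-4-[(1S,2R,5R)-2-hydroxy-5-methyl-5-(2-oxoethyl)-2-(propan-2-yl)cyclopentyl]butanal | CC(C)[C@]1(O)CC[C@](C)(CC=O)[C@H]1[C@@H](O[Si](C)(C)C(C)(C)C)CCC=O | intermediate
14 | (3R,3aS,4S,8aR)-4-(TBS-oxy)-3-hydroxy-8a-methyl-3-(propan-2-yl)-1,2,3,3a,4,5,8,8a-octahydroazulene-6-carbaldehyde | CC(C)[C@]1(O)CC[C@]2(C)CC=C(C=O)C[C@H](O[Si](C)(C)C(C)(C)C)[C@H]21 | intermediate
15 | (3R,3aS,4S,8aR)-3,4-dihydroxy-8a-methyl-3-(propan-2-yl)-1,2,3,3a,4,5,8,8a-octahydroazulene-6-carbaldehyde | CC(C)[C@]1(O)CC[C@]2(C)CC=C(C=O)C[C@H](O)[C@H]21 | intermediate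
16 | 4-acetoxybenzoyl chloride | CC(=O)Oc1ccc(cc1)C(Cl)=O | starting material
17 | [(3R,3aS,4S,8aR)-6-formyl-3-hydroxy-8a-methyl-3-(propan-2-yl)-1,2,3,3a,4,5,8,8a-octahydroazulen-4-yl] 4-acetoxybenzoate | CC(C)[C@]1(O)CC[C@]2(C)CC=C(C=O)C[C@H](OC(=O)c3ccc(OC(C)=O)cc3)[C@H]21 | intermediate (not isolated)
18 | [(3R,3aS,4S,8aR)-6-formyl-3-hydroxy-8a-methyl-3-(propan-2-yl)-1,2,3,3a,4,5,8,8a-octahydroazulen-4-yl] 4-hydroxybenzoate | CC(C)[C@]1(O)CC[C@]2(C)CC=C(C=O)C[C@H](OC(=O)c3ccc(O)cc3)[C@H]21 | target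

Total step count: 13
Longest linear sequence: 12 steps (3 → 4 → 5 → 6 → 7 → 8 → 10 → 11 → 12 → 13 → 14 → 15 → 18)

Steps most likely to fail

Step 7. What may go wrong: decarbonylation of the acyl–rhodium hydride competing with alkene insertion at 150 °C, together with only moderate facial discrimination in the sigmatropic step. The fallback sets out from 8 and returns at 11. Compound 8 is rearranged without metal (toluene, 130 °C), and aldehyde 9 is isolated and freed from its diastereomer. Isopropylmagnesium chloride/CeCl3 then adds to the aldehyde to give isopropyl carbinol F1 (epimers at the carbinol carbon). 9-BBN followed by NaOH/H2O2 hydroborates the vinyl group to give 1,5-diol F2. I2/PPh3/imidazole at 0 °C converts only the primary hydroxyl and gives primary iodide F3, and Dess–Martin oxidation gives iodo ketone F4. SmI2/HMPA in THF then forms the C3–C4 bond by an intramolecular samarium Barbier reaction and should deliver 11, with the isopropyl group expected anti to the C5 side chain.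

Step 8. What may go wrong: enolisation of the hindered ketone and β-hydride transfer from the isopropyl reagent (reduction instead of addition), or erosion of facial selectivity. The fallback sets out from 10 and returns at 11. Isopropenylmagnesium bromide/CeCl3, which has no β-hydrogen to transfer, should give isopropenyl carbinol F5 by the same anti approach. Hydrogenation of its only C=C (H2, Pd/C, EtOAc) then gives 11.

Step 6. What may go wrong: base-induced loss of HI from the vinyl iodide, or premature rearrangement at 80 °C, lowering the yield of 8. The fallback sets out from 7 and returns at 8. Iodine–lithium exchange (t-BuLi, Et2O, −78 °C) and trapping with 2-isopropoxy-4,4,5,5-tetramethyl-1,3,2-dioxaborolane give alkenylboronate F6. This is coupled with 2 under Cu(OAc)2/Et3N in air at room temperature (Chan–Lam-type oxidative C–O coupling with retention of the E geometry).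

Further compounds
F1 | step 7 | 4-[(1S)-1,4-bis(TBS-oxy)butyl]-5-[2-(TBS-oxy)ethyl]-2,5-dimethylhept-6-en-3-ol (C4, C5 as in 9; carbinol epimers) | CC(C)C(O)[C@@H]([C@@](C)(CCO[Si](C)(C)C(C)(C)C)C=C)[C@@H](O[Si](C)(C)C(C)(C)C)CCCO[Si](C)(C)C(C)(C)C
F2 | step 7 | 4-[(1S)-1,4-bis(TBS-oxy)butyl]-3-[2-(TBS-oxy)ethyl]-3,6-dimethylheptane-1,5-diol (1,5-diol from F1) | CC(C)C(O)[C@@H]([C@@](C)(CCO[Si](C)(C)C(C)(C)C)CCO)[C@@H](O[Si](C)(C)C(C)(C)C)CCCO[Si](C)(C)C(C)(C)C
F3 | step 7 | 4-[(1S)-1,4-bis(TBS-oxy)butyl]-5-[2-(TBS-oxy)ethyl]-7-iodo-2,5-dimethylheptan-3-ol (primary iodide) | CC(C)C(O)[C@@H]([C@@](C)(CCO[Si](C)(C)C(C)(C)C)CCI)[C@@H](O[Si](C)(C)C(C)(C)C)CCCO[Si](C)(C)C(C)(C)C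
F4 | step 7 | 4-[(1S)-1,4-bis(TBS-oxy)butyl]-5-[2-(TBS-oxy)ethyl]-7-iodo-2,5-dimethylheptan-3-one (iodo ketone) | CC(C)C(=O)[C@@H]([C@@](C)(CCO[Si](C)(C)C(C)(C)C)CCI)[C@@H](O[Si](C)(C)C(C)(C)C)CCCO[Si](C)(C)C(C)(C)C
F5 | step 8 | (1S,2S,3R)-2-[(1S)-1,4-bis(TBS-oxy)butyl]-3-[2-(TBS-oxy)ethyl]-3-methyl-1-(prop-1-en-2-yl)cyclopentan-1-ol | CC(=C)[C@]1(O)CC[C@](C)(CCO[Si](C)(C)C(C)(C)C)[C@H]1[C@@H](O[Si](C)(C)C(C)(C)C)CCCO[Si](C)(C)C(C)(C)C
F6 | step 6 | 2-[(1E,3S)-3,6-bis(TBS-oxy)hex-1-en-1-yl]-4,4,5,5-tetramethyl-1,3,2-dioxaborolane | CC1(C)OB(/C=C/[C@@H](O[Si](C)(C)C(C)(C)C)CCCO[Si](C)(C)C(C)(C)C)OC1(C)C
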